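The leftover I follow is c(intermediate B), told as percent of the substrate charged: what still stands as intermediate B while the feed runs.

| flask | substrate | coupling partner | remark | time |
|---|---|---|---|---|
| spring | 0.10 M (fed, over 20 h) | 1.5 equiv | run made earlier |  |
| winter | 0.10 M (fed, over 20 h) | 6 equiv | run made earlier |  |
| summer | 0.20 M (fed, over 20 h) | 3 equiv | run made earlier |  |
| flask | 0.10 M (fed, over 20 h) | 3.00 equiv |  | 15 d |

| run | time / d | intermediate B / % | target / % | substrate / % |
|---|---|---|---|---|
| spring | 0.208 | 11.7 | 1.6 | 6.7 |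
| spring | 0.625 | 27.6 | 2.7 | 14.1 |
| spring | 1.67 | 11.6 | 1.5 | 4.3 |
| spring | 5.00 | 0.4 | 0.4 | 1.0 |
| spring | 15.0 | 0.5 | 0 | 0.4 |
| winter | 0.208 | 11.5 | 1.2 | 6.0 |
| winter | 0.625 | 27.6 | 3.5 | 13.9 |
| winter | 1.67 | 12.4 | 0.8 | 5.7 |
| winter | 5.00 | 1.6 | 0 | 1.1 |
| winter | 15.0 | 0.5 | 0 | 0.5 |
| summer | 0.208 | 11.4 | 1.0 | 6.4 |
| summer | 0.625 | 25.1 | 3.5 | 14.1 |
| summer | 1.67 | 10.1 | 1.8 | 5.0 |
| summer | 5.00 | 2.0 | 0 | 0.2 |
| summer | 15.0 | 0.3 | 0 | 0.4 |

(scatter of a reading: 0.5 percentage points)

1. the moment within 15 d at which there is most intermediate B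
2. the amount of intermediate B, in percent of the substrate charged, at that time

At 0.625 d, spring and summer read 27.6% and 25.1%, so on log axes the slope reads −0.137, with the scatter of those two readings in it. I call this the charge exponent: the change in the logarithm of the percentage of intermediate B per change in the logarithm of the substrate charge. The flask has spring's charge, so the exponent takes nothing from it, and winter reads 27.6% at 6 equiv, so I leave the partner out. Per fed substrate, spring's intermediate B falls from 46.9% to 36.8%. That line on log axes, carried to the end of the feed at 0.83 d, gives me 34.5% as my estimate of the flask's peak, which I place at that time.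

The forecast says 33% at 0.85 d, lower than my figure: “B should peak at, or just after, the end of feeding”.

The flask gives 32.1% at 0.837 d, so the forecast stands.

    substrate ⇌ intermediate A (K = 0.650, k = 2.70 × 10⁻⁴ /s)
    substrate ⇌ intermediate B (K = 2.20, k = 5.70 × 10⁻⁴ /s)
    substrate ⇌ intermediate C (K = 14.0, k = 1.50 × 10⁻⁵ /s)
    intermediate B ⇌ target (K = 0.170, k = 3.70 × 10⁻⁵ /s)
    target → over-reaction product (k = 1.30 × 10⁻⁴ /s)
    coupling partner ⇌ dormant form (K = 0.180, k = 6.50 × 10⁻⁶ /s)
    substrate + intermediate B → side product (k = 3.10 × 10⁻⁴ /M/s)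

The neighbouring flask is the same recipe at 0.40 M of substrate. Starting from this flask's 32.1%, the charge exponent gives 26.5%, but the neighbouring flask gives 24.2%, so the slope between the two flasks is −0.204, steeper than the −0.137 read from the runs. The forecast's 33% does not carry over to that charge. At 15.0 d the neighbouring flask holds 47.2% as side product, each unit counted as two, twice the 21.6% of this flask.

The readings were computed from invented constants; scatter was added.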